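**Strategy.** Everything rests on cutting C4–C4a and C4''–C4a'' of the 6,8''-biflavone, so that both pyranone rings C are closed last by one twofold intramolecular Friedel–Crafts acylation. The precursor is a tetrakis(benzyloxy)biphenyl whose two remaining oxygens, O1 and O1'', already carry (Z)-3-(4-methoxyphenyl)acrylic acid arms. The step exploits the placement of these oxygens on rings A. C8a–O1 lies para to the axis carbon C6, so its two neighbours (future C4a and C8) are equivalent. C8a''–O1'' lies next to the axis carbon C8'', so only C4a'' is open. Acylation beside each oxygen therefore has a single constitutional outcome and no 6/8 scrambling can arise.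

Key step: step 9

Assumption: the SMILES fixes no configuration at the C6–C8'' axis, so the racemate is taken as the target.
Locants: in the biphenyls the unprimed ring becomes ring A of the C6-linked flavone and the primed ring becomes ring A of the C8''-linked flavone.
Geometry: OAr outranks aryl at the oxygen-bearing alkene carbon and the carboxyl carbon outranks H at the other, so the isomer with carboxyl cis to aryloxy is Z. This is the isomer drawn in 13, 14 and 15.

Step 1
Reactants: 1 5-chlororesorcinol (5-chlorobenzene-1,3-diol)
Product: 2 5-chloro-2-iodobenzene-1,3-diol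
Conditions: I2, NaHCO3, THF/H2O, 0 °C to rt
Reagents that add atoms: iodine, II
Why: Electrophilic aromatic iodination of a resorcinol in aqueous bicarbonate is known to enter C2 between the two free hydroxyls, and since C4 and C6 are also crowded by chlorine the iodine should mark the future axis carbon C6 while chlorine holds the place of O1, a pattern that halogenation or lithiation of a 3,5-bis(benzyloxy)phenol ether cannot be trusted to give.

Step 2
Reactants: 2 5-chloro-2-iodobenzene-1,3-diol
Product: 3 1,3-bis(benzyloxy)-5-chloro-2-iodobenzene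
Conditions: BnBr, K2CO3, DMF, rt to 50 °C
Reagents that add atoms: benzyl bromide, BrCc1ccccc1
Why: Twofold Williamson ether synthesis on the two acidic phenols, under which neither aryl halide reacts.

Step 3
Reactants: 4 3,5-bis(benzyloxy)phenol
Product: 5 3,5-bis(benzyloxy)-2-iodophenol
Conditions: NIS, DMF, −20 °C to 0 °C
Reagents that add atoms: N-iodosuccinimide, O=C1CCC(=O)N1I
Why: Electrophilic aromatic iodination in which the carbon between the free hydroxyl and a benzyloxy group is strongly activated and less shielded than the carbon between the two benzyloxy groups, so the iodine should mark the future C8'' next to O1''.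

Step 4
Reactants: 5 3,5-bis(benzyloxy)-2-iodophenol
Product: 6 1,5-bis(benzyloxy)-2-iodo-3-(methoxymethoxy)benzene
Conditions: MOMCl, iPr2NEt, CH2Cl2, 0 °C to rt
Reagents that add atoms: chloromethyl methyl ether, COCCl
Why: O-alkylation to the MOM acetal masks the acidic proton before metalation and puts the smallest practical group beside the future axis.

Step 5
Reactants: 6 1,5-bis(benzyloxy)-2-iodo-3-(methoxymethoxy)benzene; 3 1,3-bis(benzyloxy)-5-chloro-2-iodobenzene
Product: 9 2,6,4',6'-tetrakis(benzyloxy)-4-chloro-2'-(methoxymethoxy)biphenyl, via arylmagnesium chloride 7 (not isolated), via arylzinc chloride 8 (not isolated)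
Conditions: 6, iPrMgCl·LiCl, THF, 0 °C; ZnCl2, 0 °C to rt; then 3, Pd2(dba)3, RuPhos, THF, 65 °C
Reagents that add atoms: none
Why: Iodine–magnesium exchange, transmetalation to zinc and Negishi coupling, for which a bulky dialkylbiarylphosphine on zerovalent palladium is the established answer to biaryls with four ortho substituents; the C–I bond of 3 should add long before its C–Cl bond, and the arylzinc avoids the protodeboronation typical of 2,4,6-trioxygenated arylboron reagents.

Step 6
Reactants: 9 2,6,4',6'-tetrakis(benzyloxy)-4-chloro-2'-(methoxymethoxy)biphenyl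
Product: 11 2,6,4',6'-tetrakis(benzyloxy)biphenyl-4,2'-diol, via monophenol MOM ether 10 (not isolated)
Conditions: Pd2(dba)3, tBuXPhos, KOH, 1,4-dioxane/H2O, 100 °C; then HCl, MeOH, 50 °C
Reagents that add atoms: potassium hydroxide, [K+].[OH-]
Why: Palladium-catalysed hydroxylation of the unhindered aryl chloride (Buchwald–Hartwig-type C–O coupling with hydroxide) installs O1, and the acidification that is needed anyway is extended to hydrolysis of the MOM acetal, conditions that leave the benzyl ethers untouched.

Step 7
Reactants: 11 2,6,4',6'-tetrakis(benzyloxy)biphenyl-4,2'-diol; 12 methyl 3-(4-methoxyphenyl)propiolate (two molecules are taken up)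
Product: 13 dimethyl (2Z,2'Z)-3,3'-{[2,6,4',6'-tetrakis(benzyloxy)biphenyl-4,2'-diyl]bis(oxy)}bis[3-(4-methoxyphenyl)acrylate]
Conditions: Cs2CO3, DMF, argon, 70 °C
Reagents that add atoms: none
Why: Twofold oxa-Michael addition of the phenoxides to the alkynoate, in which anti protonation of the allenolate places the ester cis to the aryloxy group (Z), the geometry needed for ring closure.

Step 8
Reactants: 13 dimethyl (2Z,2'Z)-bis(aryloxyacrylate)
Product: 14 (2Z,2'Z)-3,3'-{[2,6,4',6'-tetrakis(benzyloxy)biphenyl-4,2'-diyl]bis(oxy)}bis[3-(4-methoxyphenyl)acrylic acid]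
Conditions: LiOH, THF/MeOH/H2O, rt; then cold 1 M HCl to pH 3
Reagents that add atoms: lithium hydroxide, [Li+].[OH-]
Why: Ester saponification by acyl–oxygen cleavage, classical for 3-aryloxycinnamates because the doubly donor-substituted alkene carbon resists conjugate attack by hydroxide, with a cold and only mildly acidic work-up to avoid decarboxylation.

Step 9
Reactants: 14 (2Z,2'Z)-bis(aryloxyacrylic acid)
Product: 16 5,7,5'',7''-tetrakis(benzyloxy)-4',4'''-dimethoxy-6,8''-biflavone, via bis(acyl trifluoroacetate) 15 (not isolated)
Conditions: (CF3CO)2O, CH2Cl2 (high dilution), 0 °C to rt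
Reagents that add atoms: none
Why: (CF3CO)2O turns each carboxyl group into an acyl trifluoroacetate (15), which ionises to a donor-stabilised acylium ion that the Z alkene keeps beside its aryloxy ring; the ring carbon next to the ether oxygen attacks, a proton is lost, and C4–C4a and C4''–C4a'' are formed. The closest known reaction type is the Ruhemann flavone synthesis, the intramolecular Friedel–Crafts acylation of a 3-aryloxycinnamic acid, run here at both ends of one molecule. Counted at the acylium carbon, the closure of ring C and that of ring C'' are each 6-exo-dig because the C–O multiple bond stays outside the new six-membered ring (6-exo-trig if the intact mixed anhydride is attacked). No stereocentre is made, but C3 and C5 of the symmetric biphenyl ring of 14 are enantiotopic, so the closure on that ring turns the C6–C8'' bond into a stereogenic axis and the achiral reagent delivers the racemate. The selectivity needed is the site of C-acylation and the substrate supplies it: either carbon beside O1 gives the same constitution, the second carbon beside O1'' is the axis carbon itself, and every attacked carbon draws on all three ring oxygens (two ortho, one para), which should let closure outrun ring trifluoroacetylation, attack on the anisyl ring and acidolysis of the benzyl ethers. Any E isomer carried along should converge on 16, since the push–pull alkene can equilibrate by reversible protonation at the carbon alpha to the carboxyl group in the trifluoroacetic acid that is formed.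

Step 10
Reactants: 16 5,7,5'',7''-tetrakis(benzyloxy)-4',4'''-dimethoxy-6,8''-biflavone
Product: 17 5,7,5'',7''-tetrahydroxy-4',4'''-dimethoxy-6,8''-biflavone (CNP0226117.0)
Conditions: H2 (1 atm), Pd/C, THF/MeOH, rt
Reagents that add atoms: none
Why: Catalytic hydrogenolysis of the four aryl benzyl ethers, routine for benzylated flavones at one atmosphere, should leave the aryl methyl ethers and the C2–C3 alkenes of the pyranones intact.

**Compound list**
1 | 5-chlororesorcinol | Oc1cc(O)cc(Cl)c1 | starting material
2 | 5-chloro-2-iodobenzene-1,3-diol | Oc1cc(Cl)cc(O)c1I | intermediate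
3 | 1,3-bis(benzyloxy)-5-chloro-2-iodobenzene | Clc1cc(OCc2ccccc2)c(I)c(OCc2ccccc2)c1 | intermediate
4 | 3,5-bis(benzyloxy)phenol | Oc1cc(OCc2ccccc2)cc(OCc2ccccc2)c1 | starting material
5 | 3,5-bis(benzyloxy)-2-iodophenol | Oc1cc(OCc2ccccc2)cc(OCc2ccccc2)c1I | intermediate
6 | 1,5-bis(benzyloxy)-2-iodo-3-(methoxymethoxy)benzene | COCOc1cc(OCc2ccccc2)cc(OCc2ccccc2)c1I | intermediate
7 | [2,4-bis(benzyloxy)-6-(methoxymethoxy)phenyl]magnesium chloride, formed in the flask | COCOc1cc(OCc2ccccc2)cc(OCc2ccccc2)c1[Mg]Cl | intermediate
8 | [2,4-bis(benzyloxy)-6-(methoxymethoxy)phenyl]zinc chloride, formed in the flask | COCOc1cc(OCc2ccccc2)cc(OCc2ccccc2)c1[Zn]Cl | intermediate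
9 | 2,6,4',6'-tetrakis(benzyloxy)-4-chloro-2'-(methoxymethoxy)biphenyl | COCOc1cc(OCc2ccccc2)cc(OCc2ccccc2)c1-c1c(OCc2ccccc2)cc(Cl)cc1OCc1ccccc1 | intermediate
10 | 2,6,4',6'-tetrakis(benzyloxy)-2'-(methoxymethoxy)biphenyl-4-ol, formed in the flask | COCOc1cc(OCc2ccccc2)cc(OCc2ccccc2)c1-c1c(OCc2ccccc2)cc(O)cc1OCc1ccccc1 | intermediate
11 | 2,6,4',6'-tetrakis(benzyloxy)biphenyl-4,2'-diol | Oc1cc(OCc2ccccc2)cc(OCc2ccccc2)c1-c1c(OCc2ccccc2)cc(O)cc1OCc1ccccc1 | intermediate
12 | methyl 3-(4-methoxyphenyl)propiolate | COC(=O)C#Cc1ccc(OC)cc1 | starting material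
13 | dimethyl (2Z,2'Z)-3,3'-{[2,6,4',6'-tetrakis(benzyloxy)biphenyl-4,2'-diyl]bis(oxy)}bis[3-(4-methoxyphenyl)acrylate] | COC(=O)/C=C(/c1ccc(OC)cc1)Oc1cc(OCc2ccccc2)c(-c2c(OCc3ccccc3)cc(OCc3ccccc3)cc2O/C(=C\C(=O)OC)c2ccc(OC)cc2)c(OCc2ccccc2)c1 | intermediate
14 | (2Z,2'Z)-3,3'-{[2,6,4',6'-tetrakis(benzyloxy)biphenyl-4,2'-diyl]bis(oxy)}bis[3-(4-methoxyphenyl)acrylic acid] | O=C(O)/C=C(/c1ccc(OC)cc1)Oc1cc(OCc2ccccc2)c(-c2c(OCc3ccccc3)cc(OCc3ccccc3)cc2O/C(=C\C(=O)O)c2ccc(OC)cc2)c(OCc2ccccc2)c1 | intermediate
15 | bis(trifluoroacetic) mixed anhydride of 14, formed in the flask | O=C(OC(=O)C(F)(F)F)/C=C(/c1ccc(OC)cc1)Oc1cc(OCc2ccccc2)c(-c2c(OCc3ccccc3)cc(OCc3ccccc3)cc2O/C(=C\C(=O)OC(=O)C(F)(F)F)c2ccc(OC)cc2)c(OCc2ccccc2)c1 | intermediate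
16 | 5,7,5'',7''-tetrakis(benzyloxy)-4',4'''-dimethoxy-6,8''-biflavone (racemic axis) | COc1ccc(-c2cc(=O)c3c(OCc4ccccc4)c(-c4c(OCc5ccccc5)cc(OCc5ccccc5)c5c(=O)cc(-c6ccc(OC)cc6)oc45)c(OCc4ccccc4)cc3o2)cc1 | intermediate
17 | 5,7,5'',7''-tetrahydroxy-4',4'''-dimethoxy-6,8''-biflavone (agathisflavone 4',4'''-dimethyl ether, CNP0226117.0) | COc1ccc(-c2cc(=O)c3c(O)c(-c4c(O)cc(O)c5c(=O)cc(-c6ccc(OC)cc6)oc45)c(O)cc3o2)cc1 | target

**Total step count:** 10.
**Longest linear sequence:** 8 (steps 3–10, or equally steps 1, 2 and 5–10).

**Steps most likely to fail**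

1. **Step 9.**
   - What may go wrong: the closure beside the axis may lag behind the unhindered one. The longer exposure to acid then invites benzyl transfer onto the electron-rich rings, ring trifluoroacetylation, or decarboxylation of the arm that is still open.
   - Fallback (carbonylative annulation in place of acylation): it sets out from 11 and comes back at 16. Iodination of 11 with two equivalents of NIS (DMF, −20 °C) should, by the same bias as in step 3, place one iodine beside each free hydroxyl. This gives 2,6,4',6'-tetrakis(benzyloxy)-3,3'-diiodobiphenyl-4,2'-diol F1. Twofold carbonylative Sonogashira coupling with 4-ethynylanisole (CO, PdCl2(dppf), Et2NH, 60 °C) leads to 2,6,4',6'-tetrakis(benzyloxy)-3,3'-bis[3-(4-methoxyphenyl)propynoyl]biphenyl-4,2'-diol F2. The secondary amine cyclises F2 in the same flask to 16 by conjugate addition, 6-endo closure and loss of amine. Site control again rests on there being only one phenol per ring.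

2. **Step 5.**
   - What may go wrong: with four oxygen substituents around the new bond, transmetalation and reductive elimination may become very slow. Reduction of the iodide, homocoupling or late insertion into the C–Cl bond could then take over.
   - Fallback (carbonyl addition and rearomatisation in place of cross-coupling): it sets out from 4 and 6 and comes back at 10. Teuber oxidation of 4 with (KSO3)2NO (KH2PO4, acetone/H2O) gives 2,6-bis(benzyloxy)-1,4-benzoquinone F3. The arylmagnesium chloride 7, made from 6 as in step 5, is added at −78 °C in the presence of LaCl3·2LiCl. The carbonyl flanked by the two benzyloxy-bearing carbons is the only one that is not a vinylogous ester. 1,2-Addition there should give 3,5-bis(benzyloxy)-4-[2,4-bis(benzyloxy)-6-(methoxymethoxy)phenyl]-4-hydroxycyclohexa-2,5-dien-1-one F4. Reductive aromatisation of this p-quinol (Zn, AcOH, THF, rt) gives 10, which the acid stage of step 6 converts into 11. Compound 3 and the hydroxylation are then not needed.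

3. **Step 7.**
   - What may go wrong: the hindered 2'-phenoxide may add slowly and reversibly to an alkynoate that the 4-methoxyphenyl group deactivates. Stalling after one addition, ester cleavage by adventitious water or erosion of the alkene geometry would then compete.
   - Fallback (vinylic substitution in place of alkyne addition): it sets out from 12, takes in 11 and comes back at 13. Hydrochlorination of 12 (LiCl, AcOH, 100 °C, anti addition) gives methyl (Z)-3-chloro-3-(4-methoxyphenyl)acrylate F5. The bis(phenoxide) of 11 (Cs2CO3, DMF, 50 °C) then displaces chloride by an irreversible addition–elimination with retention to give 13.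

**Further compounds**
F1 | step 9 | 2,6,4',6'-tetrakis(benzyloxy)-3,3'-diiodobiphenyl-4,2'-diol | Oc1c(I)c(OCc2ccccc2)cc(OCc2ccccc2)c1-c1c(OCc2ccccc2)cc(O)c(I)c1OCc1ccccc1
F2 | step 9 | 2,6,4',6'-tetrakis(benzyloxy)-3,3'-bis[3-(4-methoxyphenyl)propynoyl]biphenyl-4,2'-diol | COc1ccc(C#CC(=O)c2c(O)c(-c3c(OCc4ccccc4)cc(O)c(C(=O)C#Cc4ccc(OC)cc4)c3OCc3ccccc3)c(OCc3ccccc3)cc2OCc2ccccc2)cc1
F3 | step 5 | 2,6-bis(benzyloxy)-1,4-benzoquinone | O=C1C=C(OCc2ccccc2)C(=O)C(OCc2ccccc2)=C1
F4 | step 5 | 3,5-bis(benzyloxy)-4-[2,4-bis(benzyloxy)-6-(methoxymethoxy)phenyl]-4-hydroxycyclohexa-2,5-dien-1-one | O=C1C=C(OCc2ccccc2)C(O)(c2c(OCOC)cc(OCc3ccccc3)cc2OCc2ccccc2)C(OCc2ccccc2)=C1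
F5 | step 7 | methyl (Z)-3-chloro-3-(4-methoxyphenyl)acrylate | COC(=O)/C=C(\Cl)c1ccc(OC)cc1
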